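## Retrosynthetic overview

1. Endgame: the C19 acetate comes from selective acylation of a 3,19-diol, the acid from a Horner–Wadsworth–Emmons reaction on a C13 methyl ketone (Wacker oxidation of a but-3-enyl group), and the C7=C8 bond with its C8 methyl from a C8 ketone via the enol triflate and a Negishi methylation.
2. The axial 3-OH comes from a bulky hydride; the quaternary C4 and the trans ring fusion (C5) come from a Birch-type reductive methylation of a 4-carbomethoxy-4-en-3-one.
3. Key disconnection: ring A is cut at C1–C2 and C4–C5, a [3+3] union of a C2–C3–C4 unit (bis-silyl dienol ether of methyl acetoacetate, whose ester carbon is C19) with a ring-B keto aldehyde.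
4. Enabling feature: in ring A the oxygenated C3 lies between C2 and C4 (a 1,3-dinucleophile, with C19 at the ester level activating C4), while C1 and C5 both sit on the quaternary C10 (a 1,3-dielectrophile: C1 aldehyde, C5 ketone).
5. Ring order: ring B first (commercial cyclohexenone ketal; C9 and C10 set by asymmetric conjugate addition with enolate trapping), ring A second in the key step.

Key step: step 5

Remark: labdane numbering is used (ring A: C1–C5, C10; ring B: C5–C10); in the monocyclic compounds the ketone carbon is the future C5, the methyl-bearing carbon C10, the butenyl-bearing carbon C9 and the ketal carbon C8. Compounds 1 and 10 are taken as commercial.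

## Route

Step 1
Reactants: 1 1,4-dioxaspiro[4.5]dec-6-en-8-one
Product: 2 7-iodo-1,4-dioxaspiro[4.5]dec-6-en-8-one
Conditions: I2, pyridine, CH2Cl2, 0 °C to rt
Reagents that add atoms: iodine, [I][I]
Why: α-Iodination of the cyclohexenone by iodine and pyridine (conjugate addition of pyridine, iodination of the enolate, elimination) is a standard way to functionalise the α-carbon and should leave the ketal intact.

Step 2
Reactants: 2 7-iodo-1,4-dioxaspiro[4.5]dec-6-en-8-one; 3 methylboronic acid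
Product: 4 7-methyl-1,4-dioxaspiro[4.5]dec-6-en-8-one
Conditions: PdCl2(dppf) (5 mol %), K3PO4, dioxane/H2O, 80 °C
Reagents that add atoms: methylboronic acid (3), CB(O)O
Why: Suzuki–Miyaura coupling of the α-iodo enone should install the future C10 methyl regiospecifically; no stereocentre is formed.

Step 3
Reactants: 4 7-methyl-1,4-dioxaspiro[4.5]dec-6-en-8-one; 5 but-3-en-1-ylmagnesium bromide; 6 formaldehyde
Product: 8 (6S,7R)-6-(but-3-en-1-yl)-7-(hydroxymethyl)-7-methyl-1,4-dioxaspiro[4.5]decan-8-one, via magnesium enolate 7 (not isolated)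
Conditions: Cu(OTf)2 (4 mol %), chiral imidazolinium chloride as carbene precursor (5 mol %, the enantiomer that gives the 6S centre), Et2O, −30 °C; then CH2O (monomer in THF), −78 to −40 °C; aq. NH4Cl
Reagents that add atoms: but-3-en-1-ylmagnesium bromide (5), C=CCC[Mg]Br; formaldehyde (6), C=O
Why: Copper-catalysed asymmetric conjugate addition of a Grignard reagent to an α-substituted cyclic enone should set C9 under control of the chiral carbene ligand, and the regiodefined enolate 7 should undergo the aldol reaction with formaldehyde anti to the new butenyl group, which sets the quaternary C10 with its methyl cis to the side chain.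

Step 4
Reactants: 8 (6S,7R)-6-(but-3-en-1-yl)-7-(hydroxymethyl)-7-methyl-1,4-dioxaspiro[4.5]decan-8-one
Product: 9 (6S,7R)-6-(but-3-en-1-yl)-7-methyl-8-oxo-1,4-dioxaspiro[4.5]decane-7-carbaldehyde
Conditions: Dess–Martin periodinane, NaHCO3, CH2Cl2, 0 °C to rt
Reagents that add atoms: none
Why: Dess–Martin oxidation of the neopentyl primary alcohol should give the non-enolisable α-formyl ketone under buffered conditions that avoid retro-aldol and deformylation; no stereocentre is touched.

Step 5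
Reactants: 9 (6S,7R)-6-(but-3-en-1-yl)-7-methyl-8-oxo-1,4-dioxaspiro[4.5]decane-7-carbaldehyde; 10 1-methoxy-1,3-bis(trimethylsilyloxy)buta-1,3-diene
Product: 13 methyl (4aS,5S)-5-(but-3-en-1-yl)-6,6-(ethylenedioxy)-4a-methyl-2-oxo-2,4a,5,6,7,8-hexahydronaphthalene-1-carboxylate, via open-chain titanium aldolate 11 (not isolated), via bicyclic titanium bis-aldolate 12 (not isolated)
Conditions: TiCl4 (2.2 equiv), CH2Cl2, −78 to −20 °C; then Et3N (8 equiv), −20 °C to rt; aq. NaHCO3
Reagents that add atoms: 1-methoxy-1,3-bis(trimethylsilyloxy)buta-1,3-diene (10), COC(O[Si](C)(C)C)=CC(=C)O[Si](C)(C)C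
Why: TiCl4 binds the 1,3-keto aldehyde of 9 as a six-membered chelate, and the terminal carbon of 10 adds to the more electrophilic aldehyde in a vinylogous Mukaiyama aldol reaction (C1–C2), which gives the titanium aldolate 11 still chelated to the C5 ketone. The remaining silyl enol ether of the β-keto ester then adds through C4 to this activated ketone in an intramolecular Mukaiyama aldol reaction (C4–C5), closing ring A in a 6-(enolexo)-exo-trig mode to give 12, and Et3N then removes both titanium aldolates by E1cB elimination. The closest known reaction type is the TiCl4-mediated [3+3] cyclocondensation of 1,3-bis(silyloxy)-1,3-dienes with β-keto aldehyde equivalents, which here cannot aromatise because C10 is quaternary and so stops at the cross-conjugated dienone. No new stereocentre survives, since the centres formed at C1, C4 and C5 are erased by the eliminations, and C9 and C10 are not enolisable and are carried through unchanged. The step needs regioselectivity (terminal diene carbon to the aldehyde, central carbon to the ketone), which the reactivity gap between the aldehyde and the hindered ketone secures, and it needs ring closure before loss of the C1 oxygen, which is secured by holding the mixture cold until the base is added, so that the C1=C2 bond is formed inside the ring. The dioxolane and the terminal alkene should survive because the Lewis acid is held in the chelate at low temperature.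

Step 6
Reactants: 13 methyl (4aS,5S)-5-(but-3-en-1-yl)-6,6-(ethylenedioxy)-4a-methyl-2-oxo-2,4a,5,6,7,8-hexahydronaphthalene-1-carboxylate; 14 iodomethane
Product: 16 methyl (1S,4aR,5S,8aS)-5-(but-3-en-1-yl)-6,6-(ethylenedioxy)-1,4a-dimethyl-2-oxo-1,2,4a,5,6,7,8,8a-octahydronaphthalene-1-carboxylate, via lithium enolate 15 (not isolated)
Conditions: Li (2.2 equiv), t-BuOH (1 equiv), NH3(l)/THF, −78 °C; then MeI (excess), −78 to −33 °C; NH4Cl
Reagents that add atoms: iodomethane (14), C[I]
Why: In this Birch-type reductive alkylation, two-electron reduction of the doubly activated C4=C5 bond with axial protonation at C5 anti to the C10 methyl should give the trans ring fusion and the β-keto ester enolate 15, which is C-methylated on the face opposite the axial C10 methyl so that the ester ends axial (C19) and the new methyl equatorial, while the C1=C2 bond is kept and leaves the C3 ketone non-enolisable for steps 8 and 9.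

Step 7
Reactants: 16 methyl (1S,4aR,5S,8aS)-5-(but-3-en-1-yl)-6,6-(ethylenedioxy)-1,4a-dimethyl-2-oxo-1,2,4a,5,6,7,8,8a-octahydronaphthalene-1-carboxylate
Product: 17 methyl (1S,4aR,5S,8aS)-5-(but-3-en-1-yl)-1,4a-dimethyl-2,6-dioxo-1,2,4a,5,6,7,8,8a-octahydronaphthalene-1-carboxylate
Conditions: dilute aq. HCl, THF, 40 °C
Reagents that add atoms: water, O
Why: Acid-catalysed ketal hydrolysis should unmask the C8 ketone, and C9, now epimerisable, already holds the thermodynamically preferred equatorial side chain.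

Step 8
Reactants: 17 methyl (1S,4aR,5S,8aS)-5-(but-3-en-1-yl)-1,4a-dimethyl-2,6-dioxo-1,2,4a,5,6,7,8,8a-octahydronaphthalene-1-carboxylate
Product: 19 methyl (1S,4aR,5S,8aS)-5-(but-3-en-1-yl)-1,4a-dimethyl-2-oxo-6-(trifluoromethanesulfonyloxy)-1,2,4a,5,8,8a-hexahydronaphthalene-1-carboxylate, via potassium enolate 18 (not isolated)
Conditions: KN(SiMe3)2 (1.1 equiv), THF, −78 °C; then PhNTf2, −78 to 0 °C
Reagents that add atoms: N-phenylbis(trifluoromethanesulfonimide), O=S(=O)(N(c1ccccc1)S(=O)(=O)C(F)(F)F)C(F)(F)F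
Why: Kinetic deprotonation at the unhindered C7 methylene (C9 is tertiary and next to the quaternary C10, the C3 enone has no enolisable position and the ester no α-hydrogen) followed by O-triflation of enolate 18 should give the C7=C8 enol triflate regioselectively.

Step 9
Reactants: 19 methyl (1S,4aR,5S,8aS)-5-(but-3-en-1-yl)-1,4a-dimethyl-2-oxo-6-(trifluoromethanesulfonyloxy)-1,2,4a,5,8,8a-hexahydronaphthalene-1-carboxylate; 20 methylzinc chloride
Product: 21 methyl (1S,4aS,5R,8aS)-5-(but-3-en-1-yl)-1,4a,6-trimethyl-2-oxo-1,2,4a,5,8,8a-hexahydronaphthalene-1-carboxylate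
Conditions: Pd(PPh3)4 (5 mol %), THF, 50 °C
Reagents that add atoms: methylzinc chloride (20), C[Zn]Cl
Why: Negishi coupling of the enol triflate should place the C8 methyl on the already fixed C7=C8 double bond and tolerates the enone and the ester.

Step 10
Reactants: 21 methyl (1S,4aS,5R,8aS)-5-(but-3-en-1-yl)-1,4a,6-trimethyl-2-oxo-1,2,4a,5,8,8a-hexahydronaphthalene-1-carboxylate
Product: 22 methyl (1S,4aS,5R,8aS)-5-(but-3-en-1-yl)-1,4a,6-trimethyl-2-oxo-1,2,3,4,4a,5,8,8a-octahydronaphthalene-1-carboxylate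
Conditions: Li[HB(s-Bu)3] (L-Selectride, 1.1 equiv), THF, −78 °C; aq. NH4Cl
Reagents that add atoms: none
Why: Conjugate hydride reduction of the β-unsubstituted cyclohexenone, whose carbonyl is shielded by the quaternary C4, should remove the C1=C2 bond once it has served as a blocking group, and the hindered ester and the isolated alkenes are not reduced.

Step 11
Reactants: 22 methyl (1S,4aS,5R,8aS)-5-(but-3-en-1-yl)-1,4a,6-trimethyl-2-oxo-1,2,3,4,4a,5,8,8a-octahydronaphthalene-1-carboxylate
Product: 24 (1R,2S,4aS,5R,8aS)-5-(but-3-en-1-yl)-1-(hydroxymethyl)-1,4a,6-trimethyl-1,2,3,4,4a,5,8,8a-octahydronaphthalen-2-ol, via hydroxy ester 23 (not isolated)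
Conditions: Li[HB(s-Bu)3] (1.5 equiv), THF, −78 °C; then LiAlH4 (3 equiv), 0 °C to reflux; aq. NaOH work-up
Reagents that add atoms: none
Why: The bulky borohydride should attack the C3 ketone from the equatorial direction and give the axial alcohol (3-OH trans to the axial C19 ester and to the C10 methyl), and LiAlH4 added to the same flask then reduces the hindered C19 methyl ester to the primary alcohol.

Step 12
Reactants: 24 (1R,2S,4aS,5R,8aS)-5-(but-3-en-1-yl)-1-(hydroxymethyl)-1,4a,6-trimethyl-1,2,3,4,4a,5,8,8a-octahydronaphthalen-2-ol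
Product: 25 4-[(1R,4aS,5R,6S,8aS)-6-hydroxy-5-(hydroxymethyl)-2,5,8a-trimethyl-1,4,4a,5,6,7,8,8a-octahydronaphthalen-1-yl]butan-2-one
Conditions: PdCl2 (10 mol %), CuCl (20 mol %), O2 (1 atm), DMF/H2O, rt
Reagents that add atoms: water, O
Why: Wacker–Tsuji oxidation should convert the terminal alkene into the methyl ketone with Markovnikov selectivity, while the trisubstituted C7=C8 alkene is inert.

Step 13
Reactants: 25 4-[(1R,4aS,5R,6S,8aS)-6-hydroxy-5-(hydroxymethyl)-2,5,8a-trimethyl-1,4,4a,5,6,7,8,8a-octahydronaphthalen-1-yl]butan-2-one; 26 triethyl phosphonoacetate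
Product: 27 ethyl (2E)-5-[(1R,4aS,5R,6S,8aS)-6-hydroxy-5-(hydroxymethyl)-2,5,8a-trimethyl-1,4,4a,5,6,7,8,8a-octahydronaphthalen-1-yl]-3-methylpent-2-enoate
Conditions: NaH (4 equiv), THF, 0 °C to reflux
Reagents that add atoms: triethyl phosphonoacetate (26), CCOC(=O)CP(=O)(OCC)OCC
Why: Horner–Wadsworth–Emmons olefination of the methyl ketone should give the trisubstituted enoate with the E isomer expected to predominate, the minor Z isomer being removed by chromatography.

Step 14
Reactants: 27 ethyl (2E)-5-[(1R,4aS,5R,6S,8aS)-6-hydroxy-5-(hydroxymethyl)-2,5,8a-trimethyl-1,4,4a,5,6,7,8,8a-octahydronaphthalen-1-yl]-3-methylpent-2-enoate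
Product: 28 (2E)-5-[(1R,4aS,5R,6S,8aS)-6-hydroxy-5-(hydroxymethyl)-2,5,8a-trimethyl-1,4,4a,5,6,7,8,8a-octahydronaphthalen-1-yl]-3-methylpent-2-enoic acid
Conditions: LiOH·H2O, THF/MeOH/H2O, 50 °C; then dilute HCl to pH 3
Reagents that add atoms: lithium hydroxide, [Li+].[OH-]
Why: Saponification of the unhindered ethyl enoate should give the acid without touching any stereocentre or the double-bond geometry.

Step 15
Reactants: 28 (2E)-5-[(1R,4aS,5R,6S,8aS)-6-hydroxy-5-(hydroxymethyl)-2,5,8a-trimethyl-1,4,4a,5,6,7,8,8a-octahydronaphthalen-1-yl]-3-methylpent-2-enoic acid; 29 acetic anhydride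
Product: 30 (2E)-5-[(1R,4aS,5R,6S,8aS)-5-(acetoxymethyl)-6-hydroxy-2,5,8a-trimethyl-1,4,4a,5,6,7,8,8a-octahydronaphthalen-1-yl]-3-methylpent-2-enoic acid
Conditions: Ac2O (2.2 equiv), pyridine, CH2Cl2, 0 °C; aq. NaHCO3, then dilute HCl
Reagents that add atoms: acetic anhydride (29), CC(=O)OC(C)=O
Why: Acylation of the primary C19 hydroxyl should be much faster than that of the axial secondary C3 hydroxyl next to the quaternary C4, so limited anhydride without an acyl-transfer catalyst should give the monoacetate, and the mixed anhydride of the acid is hydrolysed on work-up.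

## Compound list

1 | 1,4-dioxaspiro[4.5]dec-6-en-8-one | O=C1C=CC2(CC1)OCCO2 | starting material
2 | 7-iodo-1,4-dioxaspiro[4.5]dec-6-en-8-one | O=C1CCC2(OCCO2)C=C1I | intermediate
3 | methylboronic acid | CB(O)O | starting material
4 | 7-methyl-1,4-dioxaspiro[4.5]dec-6-en-8-one | O=C1CCC2(OCCO2)C=C1C | intermediate
5 | but-3-en-1-ylmagnesium bromide | C=CCC[Mg]Br | starting material
6 | formaldehyde (monomer, THF solution) | C=O | starting material
7 | bromomagnesium (6S)-6-(but-3-en-1-yl)-7-methyl-1,4-dioxaspiro[4.5]dec-7-en-8-olate | Br[Mg]OC1=C(C)[C@H](CCC=C)C2(OCCO2)CC1 | intermediate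
8 | (6S,7R)-6-(but-3-en-1-yl)-7-(hydroxymethyl)-7-methyl-1,4-dioxaspiro[4.5]decan-8-one | O=C1CCC2(OCCO2)[C@@H](CCC=C)[C@]1(C)CO | intermediate
9 | (6S,7R)-6-(but-3-en-1-yl)-7-methyl-8-oxo-1,4-dioxaspiro[4.5]decane-7-carbaldehyde | O=C1CCC2(OCCO2)[C@@H](CCC=C)[C@]1(C)C=O | intermediate
10 | 1-methoxy-1,3-bis(trimethylsilyloxy)buta-1,3-diene | COC(O[Si](C)(C)C)=CC(=C)O[Si](C)(C)C | starting material
11 | open-chain titanium aldolate (C1–C2 adduct, C1 epimers, β-keto ester held as its silyl enol ether) | O=C1CCC2(OCCO2)[C@@H](CCC=C)[C@]1(C)C(O[Ti](Cl)(Cl)Cl)CC(=O)C=C(OC)O[Si](C)(C)C | intermediate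
12 | bicyclic titanium bis-aldolate (ring A closed, epimers at C1, C4 and C5) | COC(=O)C1C2(O[Ti](Cl)(Cl)Cl)CCC3(OCCO3)[C@@H](CCC=C)[C@]2(C)C(O[Ti](Cl)(Cl)Cl)CC1=O | intermediate
13 | methyl (4aS,5S)-5-(but-3-en-1-yl)-6,6-(ethylenedioxy)-4a-methyl-2-oxo-2,4a,5,6,7,8-hexahydronaphthalene-1-carboxylate | COC(=O)C1=C2CCC3(OCCO3)[C@@H](CCC=C)[C@]2(C)C=CC1=O | intermediate
14 | iodomethane | C[I] | starting material
15 | lithium enolate of 16 (C3–O–Li, C3=C4, 5-H trans to the C10 methyl) | COC(=O)C1[C@H]2CCC3(OCCO3)[C@@H](CCC=C)[C@]2(C)C=CC=1O[Li] | intermediate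
16 | methyl (1S,4aR,5S,8aS)-5-(but-3-en-1-yl)-6,6-(ethylenedioxy)-1,4a-dimethyl-2-oxo-1,2,4a,5,6,7,8,8a-octahydronaphthalene-1-carboxylate | COC(=O)[C@@]1(C)[C@H]2CCC3(OCCO3)[C@@H](CCC=C)[C@]2(C)C=CC1=O | intermediate
17 | methyl (1S,4aR,5S,8aS)-5-(but-3-en-1-yl)-1,4a-dimethyl-2,6-dioxo-1,2,4a,5,6,7,8,8a-octahydronaphthalene-1-carboxylate | COC(=O)[C@@]1(C)[C@H]2CCC(=O)[C@@H](CCC=C)[C@]2(C)C=CC1=O | intermediate
18 | potassium enolate of 17 (C8–O–K, C7=C8) | COC(=O)[C@@]1(C)[C@H]2CC=C(O[K])[C@@H](CCC=C)[C@]2(C)C=CC1=O | intermediate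
19 | methyl (1S,4aR,5S,8aS)-5-(but-3-en-1-yl)-1,4a-dimethyl-2-oxo-6-(trifluoromethanesulfonyloxy)-1,2,4a,5,8,8a-hexahydronaphthalene-1-carboxylate | COC(=O)[C@@]1(C)[C@H]2CC=C(OS(=O)(=O)C(F)(F)F)[C@@H](CCC=C)[C@]2(C)C=CC1=O | intermediate
20 | methylzinc chloride | C[Zn]Cl | starting material
21 | methyl (1S,4aS,5R,8aS)-5-(but-3-en-1-yl)-1,4a,6-trimethyl-2-oxo-1,2,4a,5,8,8a-hexahydronaphthalene-1-carboxylate | COC(=O)[C@@]1(C)[C@H]2CC=C(C)[C@@H](CCC=C)[C@]2(C)C=CC1=O | intermediate
22 | methyl (1S,4aS,5R,8aS)-5-(but-3-en-1-yl)-1,4a,6-trimethyl-2-oxo-1,2,3,4,4a,5,8,8a-octahydronaphthalene-1-carboxylate | COC(=O)[C@@]1(C)[C@H]2CC=C(C)[C@@H](CCC=C)[C@]2(C)CCC1=O | intermediate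
23 | methyl (1S,2S,4aS,5R,8aS)-5-(but-3-en-1-yl)-2-hydroxy-1,4a,6-trimethyl-1,2,3,4,4a,5,8,8a-octahydronaphthalene-1-carboxylate | COC(=O)[C@@]1(C)[C@H]2CC=C(C)[C@@H](CCC=C)[C@]2(C)CC[C@@H]1O | intermediate
24 | (1R,2S,4aS,5R,8aS)-5-(but-3-en-1-yl)-1-(hydroxymethyl)-1,4a,6-trimethyl-1,2,3,4,4a,5,8,8a-octahydronaphthalen-2-ol | OC[C@@]1(C)[C@H]2CC=C(C)[C@@H](CCC=C)[C@]2(C)CC[C@@H]1O | intermediate
25 | 4-[(1R,4aS,5R,6S,8aS)-6-hydroxy-5-(hydroxymethyl)-2,5,8a-trimethyl-1,4,4a,5,6,7,8,8a-octahydronaphthalen-1-yl]butan-2-one | OC[C@@]1(C)[C@H]2CC=C(C)[C@@H](CCC(C)=O)[C@]2(C)CC[C@@H]1O | intermediate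
26 | triethyl phosphonoacetate | CCOC(=O)CP(=O)(OCC)OCC | starting material
27 | ethyl (2E)-5-[(1R,4aS,5R,6S,8aS)-6-hydroxy-5-(hydroxymethyl)-2,5,8a-trimethyl-1,4,4a,5,6,7,8,8a-octahydronaphthalen-1-yl]-3-methylpent-2-enoate | OC[C@@]1(C)[C@H]2CC=C(C)[C@@H](CC/C(C)=C/C(=O)OCC)[C@]2(C)CC[C@@H]1O | intermediate
28 | (2E)-5-[(1R,4aS,5R,6S,8aS)-6-hydroxy-5-(hydroxymethyl)-2,5,8a-trimethyl-1,4,4a,5,6,7,8,8a-octahydronaphthalen-1-yl]-3-methylpent-2-enoic acid | OC[C@@]1(C)[C@H]2CC=C(C)[C@@H](CC/C(C)=C/C(=O)O)[C@]2(C)CC[C@@H]1O | intermediate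
29 | acetic anhydride | CC(=O)OC(C)=O | starting material
30 | (2E)-5-[(1R,4aS,5R,6S,8aS)-5-(acetoxymethyl)-6-hydroxy-2,5,8a-trimethyl-1,4,4a,5,6,7,8,8a-octahydronaphthalen-1-yl]-3-methylpent-2-enoic acid; labdane numbering (3S,4R,5S,9R,10S,13E) | CC(=O)OC[C@@]1(C)[C@H]2CC=C(C)[C@@H](CC/C(C)=C/C(=O)O)[C@]2(C)CC[C@@H]1O | target

## Step count and main risks

Total step count: 15. Longest linear sequence: 15 steps (1 to 30).

**Step 5 (key step).** The C1 titanium aldolate may eliminate before ring A closes, which would leave an open-chain E-enone that cannot cyclise, or the Lewis acid may open the dioxolane. The fallback sets out from 9 and comes back at 13, with the two bonds made one after the other under basic and buffered conditions. The dianion of methyl acetoacetate (NaH, then n-BuLi, THF, −78 °C) is added to the aldehyde to give methyl 5-[(6S,7R)-6-(but-3-en-1-yl)-7-methyl-8-oxo-1,4-dioxaspiro[4.5]decan-7-yl]-5-hydroxy-3-oxopentanoate F1. Silylation (Et3SiCl, imidazole, DMF) gives the 5-triethylsilyloxy ester F2, in which the C1 oxygen can neither lactonise nor be lost. Intramolecular Knoevenagel condensation (piperidine, AcOH, benzene, reflux with water removal) closes ring A to methyl (4aS,5S)-5-(but-3-en-1-yl)-6,6-(ethylenedioxy)-4a-methyl-2-oxo-4-(triethylsilyloxy)-2,3,4,4a,5,6,7,8-octahydronaphthalene-1-carboxylate F3. DBU in warm toluene then expels the silanol by E1cB elimination inside the ring and returns 13.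

**Step 6.** Electron transfer may go to the wrong half of the cross-conjugated dienone (loss of the C1=C2 bond or over-reduction), and the enolate may be O-methylated. The fallback sets out from 13 and comes back at 16. L-Selectride (1 equiv, THF, −78 °C) should deliver hydride to the less hindered C1 and give methyl (4aS,5S)-5-(but-3-en-1-yl)-6,6-(ethylenedioxy)-4a-methyl-2-oxo-2,3,4,4a,5,6,7,8-octahydronaphthalene-1-carboxylate F4, the classical substrate for reductive alkylation. Li/NH3 followed by MeI then gives methyl (1S,4aR,5S,8aS)-5-(but-3-en-1-yl)-6,6-(ethylenedioxy)-1,4a-dimethyl-2-oxodecahydronaphthalene-1-carboxylate F5. Dehydrogenation with IBX (DMSO, 70 °C) reintroduces the C1=C2 bond, because the C3 ketone can enolise only towards C2, and returns 16.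

**Step 3.** Facial discrimination by the chiral copper catalyst may be poor on the hindered α-methyl enone that carries the ketal next to the reacting carbon, and formaldehyde may be lost again by retro-aldol reaction. The fallback sets out from 4 and comes back at 8 by resolution. The same tandem addition run with achiral CuBr·SMe2 (10 mol %) gives 8 together with its enantiomer (6R,7S)-6-(but-3-en-1-yl)-7-(hydroxymethyl)-7-methyl-1,4-dioxaspiro[4.5]decan-8-one F6. Esterification of the mixture with (S)-2-methoxy-2-phenylacetic acid (EDC, DMAP, CH2Cl2) gives the diastereomeric esters [(6S,7R)-6-(but-3-en-1-yl)-7-methyl-8-oxo-1,4-dioxaspiro[4.5]decan-7-yl]methyl (2S)-2-methoxy-2-phenylacetate F7 and [(6R,7S)-6-(but-3-en-1-yl)-7-methyl-8-oxo-1,4-dioxaspiro[4.5]decan-7-yl]methyl (2S)-2-methoxy-2-phenylacetate F8, which are separated by chromatography. Methanolysis of F7 (K2CO3, MeOH, 0 °C) returns 8.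

## Further compounds

F1 | step 5 | methyl 5-[(6S,7R)-6-(but-3-en-1-yl)-7-methyl-8-oxo-1,4-dioxaspiro[4.5]decan-7-yl]-5-hydroxy-3-oxopentanoate | O=C1CCC2(OCCO2)[C@@H](CCC=C)[C@]1(C)C(O)CC(=O)CC(=O)OC
F2 | step 5 | methyl 5-[(6S,7R)-6-(but-3-en-1-yl)-7-methyl-8-oxo-1,4-dioxaspiro[4.5]decan-7-yl]-3-oxo-5-(triethylsilyloxy)pentanoate | O=C1CCC2(OCCO2)[C@@H](CCC=C)[C@]1(C)C(O[Si](CC)(CC)CC)CC(=O)CC(=O)OC
F3 | step 5 | methyl (4aS,5S)-5-(but-3-en-1-yl)-6,6-(ethylenedioxy)-4a-methyl-2-oxo-4-(triethylsilyloxy)-2,3,4,4a,5,6,7,8-octahydronaphthalene-1-carboxylate | COC(=O)C1=C2CCC3(OCCO3)[C@@H](CCC=C)[C@]2(C)C(O[Si](CC)(CC)CC)CC1=O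
F4 | step 6 | methyl (4aS,5S)-5-(but-3-en-1-yl)-6,6-(ethylenedioxy)-4a-methyl-2-oxo-2,3,4,4a,5,6,7,8-octahydronaphthalene-1-carboxylate | COC(=O)C1=C2CCC3(OCCO3)[C@@H](CCC=C)[C@]2(C)CCC1=O
F5 | step 6 | methyl (1S,4aR,5S,8aS)-5-(but-3-en-1-yl)-6,6-(ethylenedioxy)-1,4a-dimethyl-2-oxodecahydronaphthalene-1-carboxylate | COC(=O)[C@@]1(C)[C@H]2CCC3(OCCO3)[C@@H](CCC=C)[C@]2(C)CCC1=O
F6 | step 3 | (6R,7S)-6-(but-3-en-1-yl)-7-(hydroxymethyl)-7-methyl-1,4-dioxaspiro[4.5]decan-8-one | O=C1CCC2(OCCO2)[C@H](CCC=C)[C@@]1(C)CO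
F7 | step 3 | [(6S,7R)-6-(but-3-en-1-yl)-7-methyl-8-oxo-1,4-dioxaspiro[4.5]decan-7-yl]methyl (2S)-2-methoxy-2-phenylacetate | O=C1CCC2(OCCO2)[C@@H](CCC=C)[C@]1(C)COC(=O)[C@@H](OC)c1ccccc1
F8 | step 3 | [(6R,7S)-6-(but-3-en-1-yl)-7-methyl-8-oxo-1,4-dioxaspiro[4.5]decan-7-yl]methyl (2S)-2-methoxy-2-phenylacetate | O=C1CCC2(OCCO2)[C@H](CCC=C)[C@@]1(C)COC(=O)[C@@H](OC)c1ccccc1
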